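**Retrosynthetic overview**

- Feature: the only ring is a five-membered α-methylidene lactone – ring oxygen O1, C2 carrying the 14-oxopentadecyl chain, C3 carrying CO2H, C4 carrying the exocyclic CH2, carbonyl carbon C5. It is assembled from an aldehyde C=O (O1, C2), the ester-conjugated C=C of an allenic ester (C3, C4, the far allene carbon remaining as the CH2) and carbon monoxide (C5).
- Last disconnection: the C3 acid and the side-chain ketone are unmasked from an ethyl ester and a dioxolane in one acid hydrolysis.
- Key disconnection: C2–C3, C4–C5 and C5–O1 are cut together, giving the ketal-protected C15 aldehyde, ethyl buta-2,3-dienoate and CO.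
- The aldehyde goes back to pentadecanolide: Weinreb amide opening, MeMgBr, dioxolane formation, alcohol oxidation.
- Ring order: one ring only, the lactone, closed in the carbonylative step, which also sets C2 and C3 (trans, 2R,3S).

Key step: step 5

Assumption: which enantiomer of the chiral carbene leads to the (2R,3S) lactone cannot be derived from precedent; the one that proves to give this configuration is to be used.

**Route**

Step 1
Reactants: 1 oxacyclohexadecan-2-one (pentadecanolide)
Product: 2 15-hydroxy-N-methoxy-N-methylpentadecanamide
Conditions: MeNH(OMe)·HCl (1.5 equiv), i-PrMgCl (3 equiv), THF, −20 to 0 °C; aq. NH4Cl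
Reagents that add atoms: N,O-dimethylhydroxylamine hydrochloride, CNOC.Cl
Why: Weinreb aminolysis of an ester: the chloromagnesium amide formed in the flask attacks the lactone carbonyl and opens the unstrained 16-membered ring to the ω-hydroxy N-methoxy-N-methylamide, which the reagent does not attack further; no stereocentre is involved.

Step 2
Reactants: 2 15-hydroxy-N-methoxy-N-methylpentadecanamide
Product: 3 16-hydroxyhexadecan-2-one
Conditions: MeMgBr (3 equiv), THF, 0 °C to rt; aq. NH4Cl
Reagents that add atoms: methylmagnesium bromide, C[Mg]Br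
Why: Weinreb ketone synthesis: after the hydroxyl is deprotonated, MeMgBr adds once to the amide to give a magnesium-chelated tetrahedral adduct that collapses to the methyl ketone only on aqueous work-up, so no tertiary alcohol should form.

Step 3
Reactants: 3 16-hydroxyhexadecan-2-one
Product: 4 14-(2-methyl-1,3-dioxolan-2-yl)tetradecan-1-ol
Conditions: HOCH2CH2OH (5 equiv), p-TsOH (cat.), toluene, reflux, Dean–Stark trap
Reagents that add atoms: ethane-1,2-diol, OCCO
Why: Acid-catalysed ketalisation driven by azeotropic removal of water; the five-membered dioxolane is favoured over any mixed ketal of the primary hydroxyl, which stays free.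

Step 4
Reactants: 4 14-(2-methyl-1,3-dioxolan-2-yl)tetradecan-1-ol
Product: 5 14-(2-methyl-1,3-dioxolan-2-yl)tetradecanal
Conditions: SO3·pyridine, DMSO, Et3N, CH2Cl2, 0 °C to rt
Reagents that add atoms: none
Why: Parikh–Doering oxidation (activated DMSO) takes the primary alcohol to the aldehyde without over-oxidation, under basic non-aqueous conditions that the dioxolane tolerates.

Step 5
Reactants: 5 14-(2-methyl-1,3-dioxolan-2-yl)tetradecanal, 6 ethyl buta-2,3-dienoate, 7 carbon monoxide
Product: 9 ethyl (2R,3S)-4-methylidene-2-[13-(2-methyl-1,3-dioxolan-2-yl)tridecyl]-5-oxooxolane-3-carboxylate, via oxanickelacycle 8 (not isolated)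
Conditions: trans-1,3-bis(2-isopropylphenyl)-4,5-diphenylimidazolinium tetrafluoroborate (1.1 equiv, the enantiomer that delivers the (2R,3S) lactone), KN(SiMe3)2 (1.05 equiv), Ni(cod)2 (1.05 equiv), toluene, rt; then 5 and 6 (1.2 equiv) added slowly, −40 to 0 °C; then CO (1 atm), −78 °C to rt
Reagents that add atoms: none
Why: Proposed new method: zerovalent nickel carrying one bulky carbene should bind the aldehyde C=O and the ester-conjugated (α,β) C=C bond of allenoate 6 and couple them oxidatively, the nickel-bound ester α-carbon behaving like an enolate carbon towards the aldehyde carbon, to give oxanickelacycle 8 with nickel on the former central allene carbon; CO then inserts into the Ni–C(sp2) bond and C(acyl)–O reductive elimination releases the lactone, so that C2–C3, C4–C5 and C5–O1 are made in one flask. The closest known reaction types are the stoichiometric oxidative cyclisation of an alkene and an aldehyde on zerovalent nickel followed by carbonylation to a γ-lactone, the Mo(CO)6-mediated and Ru3(CO)12-catalysed intramolecular cyclocarbonylations of allenyl aldehydes to α-methylene-γ-butyrolactones, and nickel-catalysed reductive aldol couplings of acrylates, in which the α-carbon bonds to the aldehyde; the intermolecular union with an allenoate and its enantioselective form are new. The one ring is closed as a formal (2+2+1) hetero-Pauson–Khand annulation, O1, C2, C3 and C4 coming from the metallacycle and C5 from CO, the last bond (C5–O1) by reductive elimination from a six-membered acyl(alkoxy)nickel ring. C2 is set in the oxidative cyclisation by the chiral carbene, which has to deliver the allenoate carbon to the Si face of the bound aldehyde, and C3 is set in the same event relative to C2, the chain and the ester taking opposite faces of the metallacycle, which is also the more stable arrangement in the lactone. The step needs regioselectivity (aldehyde carbon to the ester-bearing allene carbon), trans diastereoselectivity and enantioselectivity: the first should come from the conjugation of the α,β bond with the ester, which makes it the better ligand for electron-rich nickel and leaves the orthogonal terminal C=C as the methylidene, the second from the substituents avoiding each other, the third from the ligand. Stoichiometric nickel with CO admitted only after 8 has formed keeps CO from binding the metal before the C–C bond is made, and pre-complexing the carbene keeps it from adding to the allenoate.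

Step 6
Reactants: 9 ethyl (2R,3S)-4-methylidene-2-[13-(2-methyl-1,3-dioxolan-2-yl)tridecyl]-5-oxooxolane-3-carboxylate
Product: 11 (2R,3S)-4-methylidene-5-oxo-2-(14-oxopentadecyl)oxolane-3-carboxylic acid, via keto ester 10 (not isolated)
Conditions: 6 M aq. HCl, butan-2-one, reflux
Reagents that add atoms: water, O
Why: Acid-catalysed hydrolysis: the dioxolane is cleaved first (butan-2-one takes up the diol by transketalisation), then the ethyl ester by acyl–oxygen cleavage, while the lactone, which can only reclose in acid, and the methylidene should survive; no base is present, so C3 is not deprotonated and the trans (2R,3S) centres from step 5 are kept.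

**Compound list**

1 | oxacyclohexadecan-2-one (pentadecanolide) | O=C1CCCCCCCCCCCCCCO1 | starting material
2 | 15-hydroxy-N-methoxy-N-methylpentadecanamide | CON(C)C(=O)CCCCCCCCCCCCCCO | intermediate
3 | 16-hydroxyhexadecan-2-one | CC(=O)CCCCCCCCCCCCCCO | intermediate
4 | 14-(2-methyl-1,3-dioxolan-2-yl)tetradecan-1-ol | CC1(CCCCCCCCCCCCCCO)OCCO1 | intermediate
5 | 14-(2-methyl-1,3-dioxolan-2-yl)tetradecanal | O=CCCCCCCCCCCCCCC1(C)OCCO1 | intermediate
6 | ethyl buta-2,3-dienoate | C=C=CC(=O)OCC | starting material
7 | carbon monoxide | [C-]#[O+] | starting material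
8 | oxanickelacycle formed in the flask: ethyl (4S,5R)-3-methylidene-5-[13-(2-methyl-1,3-dioxolan-2-yl)tridecyl]-2-[trans-1,3-bis(2-isopropylphenyl)-4,5-diphenylimidazolidin-2-ylidene]-1-oxa-2-nickelacyclopentane-4-carboxylate (O1, Ni2, C3 with =CH2, C4 with CO2Et, C5 with the chain; chain and ester trans; carbene stereochemistry not shown) | C=C1[Ni](=C2N(c3ccccc3C(C)C)C(c3ccccc3)C(c3ccccc3)N2c2ccccc2C(C)C)O[C@H](CCCCCCCCCCCCCC2(C)OCCO2)[C@H]1C(=O)OCC | intermediate
9 | ethyl (2R,3S)-4-methylidene-2-[13-(2-methyl-1,3-dioxolan-2-yl)tridecyl]-5-oxooxolane-3-carboxylate | C=C1C(=O)O[C@H](CCCCCCCCCCCCCC2(C)OCCO2)[C@H]1C(=O)OCC | intermediate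
10 | keto ester formed in the flask: ethyl (2R,3S)-4-methylidene-5-oxo-2-(14-oxopentadecyl)oxolane-3-carboxylate | C=C1C(=O)O[C@H](CCCCCCCCCCCCCC(C)=O)[C@H]1C(=O)OCC | intermediate
11 | (2R,3S)-4-methylidene-5-oxo-2-(14-oxopentadecyl)oxolane-3-carboxylic acid | C=C1C(=O)O[C@H](CCCCCCCCCCCCCC(C)=O)[C@H]1C(=O)O | target

**Count and risks**

Total step count: 6. Longest linear sequence: 6 steps (from 1).

Steps most likely to fail:

1. Step 5 (new nickel-mediated carbonylative coupling). What may go wrong:
   - oxidative cyclisation in the opposite sense, the aldehyde carbon bonding to the central allene carbon as is usual for unactivated allenes;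
   - oligomerisation of the allenoate on nickel;
   - nickel-mediated dimerisation of the aldehyde to an ester;
   - poor facial selectivity at the aldehyde.

   Fallback (known chemistry, from 5 to 11): an Evans syn-aldol and lactonisation to the trans paraconic acid, followed by α-methylenation. (S)-4-Benzyl-1,3-oxazolidin-2-one is N-acylated (n-BuLi, methyl 4-chloro-4-oxobutanoate, THF, −78 °C) to methyl 4-[(4S)-4-benzyl-2-oxo-1,3-oxazolidin-3-yl]-4-oxobutanoate F1. Its boron enolate (Bu2BOTf, i-Pr2NEt, CH2Cl2, −78 °C) should add to aldehyde 5 to give the syn aldol methyl (3S,4R)-3-[(4S)-4-benzyl-2-oxo-1,3-oxazolidine-3-carbonyl]-4-hydroxy-17-(2-methyl-1,3-dioxolan-2-yl)heptadecanoate F2. Its hydroxyl closes onto the methyl ester (on standing, or with a trace of pyridinium p-toluenesulfonate in dry CH2Cl2) to the trans lactone (4S)-4-benzyl-3-{(2R,3S)-2-[13-(2-methyl-1,3-dioxolan-2-yl)tridecyl]-5-oxooxolane-3-carbonyl}-1,3-oxazolidin-2-one F3. LiOH and H2O2 (THF–H2O, 0 °C) remove the auxiliary to give (2R,3S)-2-[13-(2-methyl-1,3-dioxolan-2-yl)tridecyl]-5-oxooxolane-3-carboxylic acid F4. Carboxylation at C4 with MeOMgOCO2Me (DMF, 130 °C; cold, weakly acidic work-up) should give (2R,3S)-2-[13-(2-methyl-1,3-dioxolan-2-yl)tridecyl]-5-oxooxolane-3,4-dicarboxylic acid F5 (C4 epimers). Decarboxylative methylenation (aqueous HCHO, N-methylaniline, NaOAc, AcOH, rt) should then give (2R,3S)-4-methylidene-2-[13-(2-methyl-1,3-dioxolan-2-yl)tridecyl]-5-oxooxolane-3-carboxylic acid F6. 1 M aqueous HCl in THF at rt cleaves the dioxolane, and the route is rejoined at the target 11.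

2. Step 6 (hydrolysis in hot acid). What may go wrong: migration of the exocyclic double bond into the ring, conjugate addition of chloride or water to the methylidene lactone, and acid-catalysed aldol condensation of the methyl ketone with the solvent.

   Fallback (from 5 to 11): the C3 carboxyl is carried as a tert-butyl ester, so that the end is an acidolysis at room temperature instead of a hydrolysis at reflux. tert-Butyl buta-2,3-dienoate F7 is made by the Wittig reaction of tert-butyl (triphenylphosphoranylidene)acetate with ketene generated from acetyl chloride and Et3N (CH2Cl2, 0 °C). It replaces 6 in step 5 and should give tert-butyl (2R,3S)-4-methylidene-2-[13-(2-methyl-1,3-dioxolan-2-yl)tridecyl]-5-oxooxolane-3-carboxylate F8. CF3CO2H–CH2Cl2–H2O at rt then removes the tert-butyl group and hydrolyses the dioxolane, giving 11 directly.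

3. Step 1 (lactone aminolysis). What may go wrong: incomplete opening of the macrolactone, and attack of the product alkoxide on unreacted lactone to give ester oligomers that are hard to separate from the waxy amide.

   Fallback (from 1 to 3): the methyl ketone is reached through the carboxylate instead of the amide. Saponification of 1 (KOH, MeOH–H2O, reflux; then acidification) gives 15-hydroxypentadecanoic acid F9. MeLi (4 equiv, THF, 0 °C to rt) adds once to the lithium carboxylate, and the dilithio gem-diolate resists further addition. Quenching first with Me3SiCl and then with aqueous acid releases 16-hydroxyhexadecan-2-one 3, where the route is rejoined; step 2 is then no longer needed.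

**Further compounds**

F1 | step 5 | methyl 4-[(4S)-4-benzyl-2-oxo-1,3-oxazolidin-3-yl]-4-oxobutanoate | COC(=O)CCC(=O)N1[C@@H](Cc2ccccc2)COC1=O
F2 | step 5 | methyl (3S,4R)-3-[(4S)-4-benzyl-2-oxo-1,3-oxazolidine-3-carbonyl]-4-hydroxy-17-(2-methyl-1,3-dioxolan-2-yl)heptadecanoate | COC(=O)C[C@H](C(=O)N1[C@@H](Cc2ccccc2)COC1=O)[C@H](O)CCCCCCCCCCCCCC1(C)OCCO1
F3 | step 5 | (4S)-4-benzyl-3-{(2R,3S)-2-[13-(2-methyl-1,3-dioxolan-2-yl)tridecyl]-5-oxooxolane-3-carbonyl}-1,3-oxazolidin-2-one | C1C(=O)O[C@H](CCCCCCCCCCCCCC2(C)OCCO2)[C@H]1C(=O)N1[C@@H](Cc2ccccc2)COC1=O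
F4 | step 5 | (2R,3S)-2-[13-(2-methyl-1,3-dioxolan-2-yl)tridecyl]-5-oxooxolane-3-carboxylic acid | C1C(=O)O[C@H](CCCCCCCCCCCCCC2(C)OCCO2)[C@H]1C(=O)O
F5 | step 5 | (2R,3S)-2-[13-(2-methyl-1,3-dioxolan-2-yl)tridecyl]-5-oxooxolane-3,4-dicarboxylic acid (C4 epimers) | OC(=O)C1C(=O)O[C@H](CCCCCCCCCCCCCC2(C)OCCO2)[C@H]1C(=O)O
F6 | step 5 | (2R,3S)-4-methylidene-2-[13-(2-methyl-1,3-dioxolan-2-yl)tridecyl]-5-oxooxolane-3-carboxylic acid | C=C1C(=O)O[C@H](CCCCCCCCCCCCCC2(C)OCCO2)[C@H]1C(=O)O
F7 | step 6 | tert-butyl buta-2,3-dienoate | C=C=CC(=O)OC(C)(C)C
F8 | step 6 | tert-butyl (2R,3S)-4-methylidene-2-[13-(2-methyl-1,3-dioxolan-2-yl)tridecyl]-5-oxooxolane-3-carboxylate | C=C1C(=O)O[C@H](CCCCCCCCCCCCCC2(C)OCCO2)[C@H]1C(=O)OC(C)(C)C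
F9 | step 1 | 15-hydroxypentadecanoic acid | OCCCCCCCCCCCCCCC(=O)O
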